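**Retrosynthetic overview**
- Feature: hopeafuran is a 2-arylbenzofuran bridged from C3 to C4. The bonds O1–C2 and C3–C6' (to resorcinol ring B) are the two bonds that one palladium cycle makes from an ortho-alkynylphenol and an aryl electrophile. C3–C6' is also a bond of the seven-membered ring (C=O carbon, C4, C3a, C3, C6', C1', CH).
- The only stereocentre is a doubly benzylic CH next to the ketone. The ketone carbon therefore stays as sp3 CH(CO2Me) through every basic step and is unmasked last (enolate hydroxylation, ester reduction, glycol cleavage), before neutral hydrogenolysis.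
- Key disconnection: furan and seven-membered ring open together to an alkynylresorcinol (ring A) and a ring B aryl triflate, held on two adjacent sp3 carbons.
- Precursor: alkyne by Sonogashira coupling on a ring A iodide; ring A by arylation of a zinc ester enolate; triflate from the lactone oxygen of a 4-arylchroman-2-one; stereocentre by rhodium/(S)-SEGPHOS 1,4-addition to 5,7-bis(benzyloxy)coumarin.
- Ring order: the coumarin lactone ring only serves to set the stereocentre and is then opened; furan and seven-membered ring form in one step.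

Key step: step 9

Remark: ring A is the benzo ring of the benzofuran, and ring B is the resorcinol ring (C1' on the stereocentre, oxygens at C2' and C4', C6' bonded to C3). The carbon that ends as the ketone is carried as a mixture of epimers and drawn without configuration. The sense of induction in step 2 is assumed to follow that of the parent coumarin.

**Route**

Step 1
Reactants: 1 5,7-dihydroxycoumarin
Product: 2 5,7-bis(benzyloxy)coumarin
Conditions: BnBr (2.4 equiv), K2CO3 (3 equiv), DMF, 60 °C
Reagents that add atoms: benzyl bromide, BrCc1ccccc1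
Why: Williamson etherification of the two acidic phenols, with benzyl chosen because it leaves at the end under neutral hydrogenolysis; the lactone is inert to anhydrous carbonate.

Step 2
Reactants: 2 5,7-bis(benzyloxy)coumarin; 3 4-(benzyloxy)phenylboronic acid
Product: 4 (S)-5,7-bis(benzyloxy)-4-[4-(benzyloxy)phenyl]chroman-2-one
Conditions: Rh(acac)(C2H4)2 (3 mol %), (S)-SEGPHOS (3.3 mol %), 3 (4 equiv), 1,4-dioxane/H2O 10:1, 60 °C
Reagents that add atoms: none
Why: Rhodium-catalysed asymmetric 1,4-addition of an arylboronic acid (Hayashi–Miyaura reaction) is established for coumarins, where (R)-SEGPHOS gives (R)-4-arylchroman-2-ones, so with the same CIP order at C4 the (S)-ligand should steer the arylrhodium to the face that sets the S centre; excess boronic acid offsets protodeboronation and the lower electrophilicity of the dialkoxycoumarin.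

Step 3
Reactants: 4 (S)-5,7-bis(benzyloxy)-4-[4-(benzyloxy)phenyl]chroman-2-one
Product: 6 methyl (S)-3-[2,4-bis(benzyloxy)-6-(trifluoromethylsulfonyloxy)phenyl]-3-[4-(benzyloxy)phenyl]propanoate, via sodium phenoxide ester 5 (not isolated)
Conditions: NaOMe (1.0 equiv, concentrated MeOH solution), THF, 0 °C; then PhNTf2 (1.15 equiv), 0 °C to rt
Reagents that add atoms: sodium methoxide, C[O-].[Na+]; N-phenylbis(trifluoromethanesulfonimide), O=S(=O)(N(c1ccccc1)S(=O)(=O)C(F)(F)F)C(F)(F)F
Why: Transesterification of the aryl lactone by one equivalent of methoxide is driven by release of the much less basic phenoxide, and O-sulfonylation of that phenoxide in the same flask forestalls relactonisation and turns the former lactone oxygen into the leaving group of the key step; the stereocentre is β to the carbonyl and is not touched.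

Step 4
Reactants: 7 5-bromoresorcinol
Product: 8 1-bromo-3,5-bis(tert-butyldimethylsilyloxy)benzene
Conditions: TBSCl (2.3 equiv), imidazole (4 equiv), DMF, rt
Reagents that add atoms: tert-butyldimethylsilyl chloride, CC(C)(C)[Si](C)(C)Cl
Why: Standard silylation of phenols; the aryl silyl ethers withstand the zinc enolate, iodination and Sonogashira steps and later leave with buffered fluoride without harm to triflate, ester or benzyl ethers.

Step 5
Reactants: 6 triflate ester from step 3; 8 1-bromo-3,5-bis(tert-butyldimethylsilyloxy)benzene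
Product: 11 methyl (3S)-3-[2,4-bis(benzyloxy)-6-(trifluoromethylsulfonyloxy)phenyl]-3-[4-(benzyloxy)phenyl]-2-[3,5-bis(tert-butyldimethylsilyloxy)phenyl]propanoate (C2 epimers), via lithium enolate 9 (not isolated), via chlorozinc enolate 10 (not isolated)
Conditions: LiN(SiMe3)2 (1.05 equiv), THF, −78 °C; ZnCl2 (1.1 equiv), −78 °C to rt; 8 (1.2 equiv), [Pd(μ-Br)(P(t-Bu)3)]2 (2.5 mol %), THF/toluene, rt to 40 °C
Reagents that add atoms: none
Why: Negishi-type α-arylation of a zinc ester enolate, in which the monoligated palladium released from the P(t-Bu)3 dimer inserts into the unhindered C–Br bond of 8 far faster than into the ortho-blocked C–OTf bond in a weakly polar medium, the zinc enolate is too mild to attack the sulfonate or to deprotonate the product, and the new α-centre is uncontrolled but erased later while the β-centre is not acidic.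

Step 6
Reactants: 11 α-aryl ester from step 5
Product: 12 methyl (3S)-3-[2,4-bis(benzyloxy)-6-(trifluoromethylsulfonyloxy)phenyl]-3-[4-(benzyloxy)phenyl]-2-[2-iodo-3,5-bis(tert-butyldimethylsilyloxy)phenyl]propanoate (C2 epimers)
Conditions: NIS (1.05 equiv), CF3CO2H (10 mol %), MeCN/CH2Cl2, 0 °C, dark
Reagents that add atoms: N-iodosuccinimide, O=C1CCC(=O)N1I
Why: Electrophilic aromatic iodination, in which ring A is the only ring with two donor oxygens and no acceptor (ring B is deactivated by the triflate, the 4-benzyloxyphenyl ring has a single donor), and attack para to one silyloxy group and ortho to the other (C2, equivalent to C6) is favoured over the position between the two bulky silyloxy groups.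

Step 7
Reactants: 12 aryl iodide from step 6; 13 1-(benzyloxy)-4-ethynylbenzene
Product: 14 methyl (3S)-3-[2,4-bis(benzyloxy)-6-(trifluoromethylsulfonyloxy)phenyl]-3-[4-(benzyloxy)phenyl]-2-[2-{[4-(benzyloxy)phenyl]ethynyl}-3,5-bis(tert-butyldimethylsilyloxy)phenyl]propanoate (C2 epimers)
Conditions: PdCl2(PPh3)2 (5 mol %), CuI (10 mol %), Et3N/THF 1:1, 40 °C
Reagents that add atoms: none
Why: Sonogashira coupling, in which oxidative addition into the C–I bond is much faster than into the hindered C–OTf bond at this temperature, while the silyl ether on the neighbouring oxygen prevents premature cyclisation.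

Step 8
Reactants: 14 bis-silyl ether from step 7
Product: 15 methyl (3S)-3-[2,4-bis(benzyloxy)-6-(trifluoromethylsulfonyloxy)phenyl]-3-[4-(benzyloxy)phenyl]-2-[2-{[4-(benzyloxy)phenyl]ethynyl}-3,5-dihydroxyphenyl]propanoate (C2 epimers)
Conditions: Bu4NF (2.2 equiv), AcOH (2.4 equiv), THF, 0 °C
Reagents that add atoms: none
Why: Fluoride cleavage of aryl silyl ethers, buffered with acetic acid so that neither free phenoxide nor unbuffered fluoride is present to close the furan early or to cleave the triflate.

Step 9
Reactants: 15 alkynylresorcinol aryl triflate from step 8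
Product: 16 tetracyclic ester: 2-[4-(benzyloxy)phenyl]-6-hydroxybenzofuran with C3 bonded to C6' of ring B and C4 bonded to CH(CO2Me); that carbon is bonded to the (S)-CH[4-(benzyloxy)phenyl] on C1' of ring B; benzyloxy groups at C2' and C4' (epimers at the ester carbon)
Conditions: Pd(PPh3)4 (10 mol %), K2CO3 (3 equiv), dry degassed DMF (0.01 M), 80 °C
Reagents that add atoms: none
Why: Proposed new method: zerovalent palladium inserts into the C–OTf bond of ring B, the resulting cationic arylpalladium binds the alkyne from the flank of ring A that carries the tether, the potassium phenoxide on the opposite flank attacks the distal alkyne carbon anti to the metal, and the 3-benzofuranyl(aryl)palladium so formed (an eight-membered palladacycle) collapses by reductive elimination. The closest known reaction type is the intermolecular palladium-catalysed annulation of ortho-alkynylphenols with aryl halides or triflates to 2,3-disubstituted benzofurans; new here is that the aryl electrophile hangs from the carbon that becomes C4, so that the C3–aryl bond closes a second ring. The furan closes 5-endo-dig through O1–C2, and the seven-membered ring closes through C3–C6' by contraction of the palladacycle. No stereocentre is made: the diarylmethine carbon is β to the ester and far too weakly acidic for K2CO3, so its S configuration is carried through, and scrambling at the ester carbon is harmless. The step needs O-attack rather than C-attack on the alkyne and oxypalladation rather than 7-exo-dig carbopalladation; carbonate ionises the phenols but not the ester α-CH, of the two phenoxides only the one next to the alkyne is within reach, the halide-free cationic palladium is a strong π-acid, and high dilution disfavours intermolecular coupling. Should the furan close before the metal arrives, C3–H arylation of that benzofuran by the same arylpalladium would lead to 16 as well.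

Step 10
Reactants: 16 tetracyclic phenol ester from step 9
Product: 17 6-O-benzyl ether of 16 (five benzyl ethers; S at the diarylmethine carbon; epimers at the ester carbon)
Conditions: BnBr (1.2 equiv), K2CO3 (1.5 equiv), acetone, 50 °C
Reagents that add atoms: benzyl bromide, BrCc1ccccc1
Why: Williamson etherification of the single remaining phenol, needed because the enolate chemistry and the Pb(OAc)4 that follow do not tolerate a free phenol; carbonate is too weak to C-alkylate the ester.

Step 11
Reactants: 17 pentabenzyl tetracyclic ester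
Product: 19 tertiary α-hydroxy ester: 17 with OH in place of H on the ester-bearing ring carbon (S at the diarylmethine carbon; carbinol configuration open), via potassium enolate 18 (not isolated)
Conditions: KN(SiMe3)2 (1.2 equiv), THF, −78 °C; 2-(phenylsulfonyl)-3-phenyloxaziridine (1.5 equiv), −78 °C; AcOH quench
Reagents that add atoms: 2-(phenylsulfonyl)-3-phenyloxaziridine, O=S(=O)(N1OC1c1ccccc1)c1ccccc1
Why: Enolate hydroxylation with an N-sulfonyloxaziridine (Davis oxidation), in which the α-aryl ester is deprotonated cleanly while the diarylmethine CH is far too weakly acidic for the amide base, and the configuration of the new carbinol carbon is irrelevant because it becomes the ketone carbon.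

Step 12
Reactants: 19 α-hydroxy ester
Product: 20 1,2-diol: ring carbon bearing OH and CH2OH in place of OH and CO2Me (S at the diarylmethine carbon)
Conditions: LiAlH4 (2 equiv), THF, 0 °C to rt; aq potassium sodium tartrate work-up
Reagents that add atoms: none
Why: Hydride reduction of the ester to the primary alcohol, preferred to saponification because a small hydride reaches the crowded tertiary ester more readily than hydroxide; aryl ethers and the benzofuran are inert.

Step 13
Reactants: 20 1,2-diol
Product: 21 (S)-penta-O-benzylhopeafuran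
Conditions: Pb(OAc)4 (1.1 equiv), CH2Cl2, 0 °C, 15 min; filtration through silica
Reagents that add atoms: none
Why: Glycol cleavage with Pb(OAc)4 (Criegee oxidation) excises the former ester carbon as formaldehyde and unveils the ketone within minutes at 0 °C in a non-basic medium, so that the now acidic α-CH is not enolised.

Step 14
Reactants: 21 (S)-penta-O-benzylhopeafuran
Product: 22 (S)-hopeafuran
Conditions: H2 (1 atm), Pd/C (10 wt %), EtOAc/MeOH 1:1, rt, stopped at full debenzylation
Reagents that add atoms: none
Why: Catalytic hydrogenolysis of the five aryl benzyl ethers under neutral conditions, with no base or strong acid to enolise the doubly benzylic α-CH; the tetrasubstituted furan double bond and the hindered conjugated ketone are reduced much more slowly than O-benzyl groups are cleaved.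

**Compound list**
1 | 5,7-dihydroxycoumarin | O=c1ccc2c(O)cc(O)cc2o1 | starting material
2 | 5,7-bis(benzyloxy)coumarin | O=c1ccc2c(OCc3ccccc3)cc(OCc3ccccc3)cc2o1 | intermediate
3 | 4-(benzyloxy)phenylboronic acid | OB(O)c1ccc(OCc2ccccc2)cc1 | starting material
4 | (S)-5,7-bis(benzyloxy)-4-[4-(benzyloxy)phenyl]chroman-2-one | O=C1C[C@@H](c2ccc(OCc3ccccc3)cc2)c2c(OCc3ccccc3)cc(OCc3ccccc3)cc2O1 | intermediate
5 | sodium phenoxide of methyl (S)-3-[2,4-bis(benzyloxy)-6-hydroxyphenyl]-3-[4-(benzyloxy)phenyl]propanoate | COC(=O)C[C@@H](c1ccc(OCc2ccccc2)cc1)c1c([O-])cc(OCc2ccccc2)cc1OCc1ccccc1.[Na+] | intermediate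
6 | methyl (S)-3-[2,4-bis(benzyloxy)-6-(trifluoromethylsulfonyloxy)phenyl]-3-[4-(benzyloxy)phenyl]propanoate | COC(=O)C[C@@H](c1ccc(OCc2ccccc2)cc1)c1c(OS(=O)(=O)C(F)(F)F)cc(OCc2ccccc2)cc1OCc1ccccc1 | intermediate
7 | 5-bromoresorcinol | Oc1cc(O)cc(Br)c1 | starting material
8 | 1-bromo-3,5-bis(tert-butyldimethylsilyloxy)benzene | CC(C)(C)[Si](C)(C)Oc1cc(Br)cc(O[Si](C)(C)C(C)(C)C)c1 | intermediate
9 | lithium enolate of 6 | COC([O-])=C[C@@H](c1ccc(OCc2ccccc2)cc1)c1c(OS(=O)(=O)C(F)(F)F)cc(OCc2ccccc2)cc1OCc1ccccc1.[Li+] | intermediate
10 | chlorozinc enolate of 6 | COC(O[Zn]Cl)=C[C@@H](c1ccc(OCc2ccccc2)cc1)c1c(OS(=O)(=O)C(F)(F)F)cc(OCc2ccccc2)cc1OCc1ccccc1 | intermediate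
11 | α-[3,5-bis(silyloxy)phenyl] triflate ester (3S, C2 epimers) | COC(=O)C(c1cc(O[Si](C)(C)C(C)(C)C)cc(O[Si](C)(C)C(C)(C)C)c1)[C@@H](c1ccc(OCc2ccccc2)cc1)c1c(OS(=O)(=O)C(F)(F)F)cc(OCc2ccccc2)cc1OCc1ccccc1 | intermediate
12 | ring A 2-iodide of 11 | COC(=O)C(c1cc(O[Si](C)(C)C(C)(C)C)cc(O[Si](C)(C)C(C)(C)C)c1I)[C@@H](c1ccc(OCc2ccccc2)cc1)c1c(OS(=O)(=O)C(F)(F)F)cc(OCc2ccccc2)cc1OCc1ccccc1 | intermediate
13 | 1-(benzyloxy)-4-ethynylbenzene | C#Cc1ccc(OCc2ccccc2)cc1 | starting material
14 | bis-silylated diarylalkyne triflate ester | COC(=O)C(c1cc(O[Si](C)(C)C(C)(C)C)cc(O[Si](C)(C)C(C)(C)C)c1C#Cc1ccc(OCc2ccccc2)cc1)[C@@H](c1ccc(OCc2ccccc2)cc1)c1c(OS(=O)(=O)C(F)(F)F)cc(OCc2ccccc2)cc1OCc1ccccc1 | intermediate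
15 | alkynylresorcinol aryl triflate (key-step precursor) | COC(=O)C(c1cc(O)cc(O)c1C#Cc1ccc(OCc2ccccc2)cc1)[C@@H](c1ccc(OCc2ccccc2)cc1)c1c(OS(=O)(=O)C(F)(F)F)cc(OCc2ccccc2)cc1OCc1ccccc1 | intermediate
16 | tetracyclic 6-hydroxybenzofuran ester (key-step product) | COC(=O)C1c2cc(O)cc3oc(-c4ccc(OCc5ccccc5)cc4)c(c23)-c2cc(OCc4ccccc4)cc(OCc4ccccc4)c2[C@@H]1c1ccc(OCc2ccccc2)cc1 | intermediate
17 | pentabenzyl tetracyclic ester | COC(=O)C1c2cc(OCc4ccccc4)cc3oc(-c4ccc(OCc5ccccc5)cc4)c(c23)-c2cc(OCc4ccccc4)cc(OCc4ccccc4)c2[C@@H]1c1ccc(OCc2ccccc2)cc1 | intermediate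
18 | potassium enolate of 17 | COC([O-])=C1c2cc(OCc4ccccc4)cc3oc(-c4ccc(OCc5ccccc5)cc4)c(c23)-c2cc(OCc4ccccc4)cc(OCc4ccccc4)c2[C@@H]1c1ccc(OCc2ccccc2)cc1.[K+] | intermediate
19 | tertiary α-hydroxy ester | COC(=O)C1(O)c2cc(OCc4ccccc4)cc3oc(-c4ccc(OCc5ccccc5)cc4)c(c23)-c2cc(OCc4ccccc4)cc(OCc4ccccc4)c2[C@@H]1c1ccc(OCc2ccccc2)cc1 | intermediate
20 | 1,2-diol | OCC1(O)c2cc(OCc4ccccc4)cc3oc(-c4ccc(OCc5ccccc5)cc4)c(c23)-c2cc(OCc4ccccc4)cc(OCc4ccccc4)c2[C@@H]1c1ccc(OCc2ccccc2)cc1 | intermediate
21 | (S)-penta-O-benzylhopeafuran | O=C1c2cc(OCc4ccccc4)cc3oc(-c4ccc(OCc5ccccc5)cc4)c(c23)-c2cc(OCc4ccccc4)cc(OCc4ccccc4)c2[C@@H]1c1ccc(OCc2ccccc2)cc1 | intermediate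
22 | (S)-hopeafuran | O=C1c2cc(O)cc3oc(-c4ccc(O)cc4)c(c23)-c2cc(O)cc(O)c2[C@@H]1c1ccc(O)cc1 | target

**Step count**
- Total step count: 14.
- Longest linear sequence: 13 steps (steps 1–3 and 5–14, from 5,7-dihydroxycoumarin).

**Steps most likely to fail**

1. Step 9 (key step).
- What may go wrong: syn carbopalladation of the alkyne may outrun phenoxide attack. The sulfonate may be lost by hydrolysis or by triflyl transfer to a phenoxide. The reaction may also stall after plain cycloisomerisation, because PPh3-ligated palladium is a modest C–H arylation catalyst.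
- Fallback: it sets out from 15 and separates the two bond formations, each by known chemistry. Cycloisomerisation of the ortho-alkynylphenol with a carbophilic gold catalyst (AuCl(PPh3)/AgOTf, toluene, rt) should give the 3-unsubstituted 2-arylbenzofuran triflate F1. Benzylation (BnBr, K2CO3, acetone) gives its 6-benzyl ether F2. Intramolecular direct arylation of the nucleophilic C3–H by concerted metalation–deprotonation (Pd(OAc)2, PCy3·HBF4, pivalic acid, K2CO3, DMA, 100 °C) then closes the seven-membered ring. The fallback comes back to the route at 17.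

2. Step 5.
- What may go wrong: the triflyl group may be transferred from ring B to the enolate. Palladium may insert into the C–OTf bond. The β-branched enolate may also couple too slowly.
- Fallback: it sets out from 4 and defers the triflate until after the C–C bond is made. Phenoxide 5 is generated as in step 3 but trapped with chloromethyl methyl ether to give the methoxymethyl ether ester F3. With no sulfonate in the molecule, conventional palladium-catalysed α-arylation of the lithium enolate with 8 (LiN(SiMe3)2, Pd(dba)2, P(t-Bu)3, toluene, rt) gives the α-aryl ester F4. The phenolic acetal is removed with NaHSO4·SiO2 in CH2Cl2, which spares aryl silyl ethers, to give the phenol F5. Immediate triflation (Tf2O, pyridine, CH2Cl2, 0 °C) comes back to the route at 11.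

3. Step 6.
- What may go wrong: iodination may occur between the two silyloxy groups or on another alkoxyarene ring. The reaction may also be sluggish at the crowded position next to the branched side chain.
- Fallback: it sets out from 8 and places the halogen while ring A is the only arene present. NIS in MeCN should give 1-bromo-2-iodo-3,5-bis(tert-butyldimethylsilyloxy)benzene F6. Sonogashira coupling with 13 at the C–I bond (PdCl2(PPh3)2, CuI, Et3N, rt) gives the bromo diarylalkyne F7. F7 then takes the place of 8 in the arylation of chlorozinc enolate 10 under the conditions of step 5, where the neutral zinc enolate avoids base-induced carbocyclisation onto the alkyne. The fallback comes back to the route at 14.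

**Further compounds**
F1 | step 9 | methyl (3S)-3-[2,4-bis(benzyloxy)-6-(trifluoromethylsulfonyloxy)phenyl]-3-[4-(benzyloxy)phenyl]-2-{2-[4-(benzyloxy)phenyl]-6-hydroxybenzofuran-4-yl}propanoate | COC(=O)C(c1cc(O)cc2oc(-c3ccc(OCc4ccccc4)cc3)cc12)[C@@H](c1ccc(OCc2ccccc2)cc1)c1c(OS(=O)(=O)C(F)(F)F)cc(OCc2ccccc2)cc1OCc1ccccc1
F2 | step 9 | 6-O-benzyl ether of F1 | COC(=O)C(c1cc(OCc3ccccc3)cc2oc(-c3ccc(OCc4ccccc4)cc3)cc12)[C@@H](c1ccc(OCc2ccccc2)cc1)c1c(OS(=O)(=O)C(F)(F)F)cc(OCc2ccccc2)cc1OCc1ccccc1
F3 | step 5 | methyl (S)-3-[2,4-bis(benzyloxy)-6-(methoxymethoxy)phenyl]-3-[4-(benzyloxy)phenyl]propanoate | COC(=O)C[C@@H](c1ccc(OCc2ccccc2)cc1)c1c(OCOC)cc(OCc2ccccc2)cc1OCc1ccccc1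
F4 | step 5 | methyl (3S)-3-[2,4-bis(benzyloxy)-6-(methoxymethoxy)phenyl]-3-[4-(benzyloxy)phenyl]-2-[3,5-bis(tert-butyldimethylsilyloxy)phenyl]propanoate | COC(=O)C(c1cc(O[Si](C)(C)C(C)(C)C)cc(O[Si](C)(C)C(C)(C)C)c1)[C@@H](c1ccc(OCc2ccccc2)cc1)c1c(OCOC)cc(OCc2ccccc2)cc1OCc1ccccc1
F5 | step 5 | methyl (3S)-3-[2,4-bis(benzyloxy)-6-hydroxyphenyl]-3-[4-(benzyloxy)phenyl]-2-[3,5-bis(tert-butyldimethylsilyloxy)phenyl]propanoate | COC(=O)C(c1cc(O[Si](C)(C)C(C)(C)C)cc(O[Si](C)(C)C(C)(C)C)c1)[C@@H](c1ccc(OCc2ccccc2)cc1)c1c(O)cc(OCc2ccccc2)cc1OCc1ccccc1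
F6 | step 6 | 1-bromo-2-iodo-3,5-bis(tert-butyldimethylsilyloxy)benzene | CC(C)(C)[Si](C)(C)Oc1cc(Br)c(I)c(O[Si](C)(C)C(C)(C)C)c1
F7 | step 6 | 1-bromo-2-{[4-(benzyloxy)phenyl]ethynyl}-3,5-bis(tert-butyldimethylsilyloxy)benzene | CC(C)(C)[Si](C)(C)Oc1cc(Br)c(C#Cc2ccc(OCc3ccccc3)cc2)c(O[Si](C)(C)C(C)(C)C)c1
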